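**Plan**

- Cuts: (a) the central CH2–CH2 bond of the bridge, which divides the target into two bicycles that are the same trans-fused oxepane–cyclohexane and both derive from one enone, 22; (b) in 22, the ring A bond between the ring-fusion CH–O carbon and its neighbouring ring CH2; (c) the oxepane O–C(CH3)2 bond; (d) the bond from the quaternary carbon to its two-carbon arm.
- Enabling feature: in ring A (the methylenecyclohexane fused to hydroxy-oxepane ring B) the ring-fusion CH–O carbon is three bonds (two ring CH2 groups) from the ring carbon that carries the exocyclic methylene. An α-alkoxy radical on a finished ring B can therefore close ring A onto a vinyl ketone whose carbonyl carbon is that ring carbon.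
- Forward order: geraniol → quaternary carbon → ring B → dienone arm → ring A (radical closure) → enone 22. Enone 22 serves once as Michael acceptor (left half) and once, after sulfinate and methyl addition, as sulfone nucleophile (right half). Union is followed by methylenation, desulfonylation, acetylation and desilylation.
- Stereochemistry: Sharpless epoxidation and invertive alkynylalane opening (quaternary carbon); Shi epoxidation with the L-fructose-derived ketone (oxepane carbinol); chair-like radical closure (ring fusion); axial protonation or equilibration (bridge-bearing CH of each half); equatorial methyl addition (tertiary acetate carbon).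

Key step: step 13

Remark: the sulfonyl-bearing carbon made in step 18 (and the selenium- or oxirane-bearing carbons of three fallback compounds) forms as both epimers and is later reduced to CH2 or reset, so it is left undefined in names and SMILES. TBS = tert-butyldimethylsilyl, TMS = trimethylsilyl, Tf = trifluoromethanesulfonyl.

Step 1
Reactants: 1 geraniol
Product: 2 (2S,3S)-2,3-epoxygeraniol
Conditions: Ti(Oi-Pr)4 (5 mol %), L-(+)-diethyl tartrate (6 mol %), t-BuOOH, 4 Å MS, CH2Cl2, −20 °C
Reagents that add atoms: tert-butyl hydroperoxide CC(C)(C)OO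
Why: Sharpless asymmetric epoxidation, in which the titanium–L-tartrate complex binds the allylic hydroxyl and delivers oxygen to one face of the 2,3-alkene only, sets C2 and C3 as (2S,3S) and leaves the remote trisubstituted alkene alone.

Step 2
Reactants: 2 (2S,3S)-2,3-epoxygeraniol; 3 (trimethylsilyl)acetylene
Product: 7 (2R,3S)-3-ethynyl-3,7-dimethyloct-6-ene-1,2-diol, via lithium (trimethylsilyl)acetylide 4 (not isolated), via diethyl[(trimethylsilyl)ethynyl]alane 5 (not isolated), via C-silylated diol 6 (not isolated)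
Conditions: 3, n-BuLi, toluene, 0 °C; Et2AlCl, 0 °C; 2, 0 °C → rt; aq. KNaC4H4O6 (potassium sodium tartrate); then K2CO3, MeOH, rt
Reagents that add atoms: none
Why: Organoalane opening of a 2,3-epoxy alcohol, in which aluminium bound to the primary alkoxide activates the epoxide and the alkynyl group attacks C3 (the carbon that best carries positive charge) with inversion, builds the quaternary centre as 3S while C2 keeps its oxygen, and methanolysis then cleaves the C–Si bond.

Step 3
Reactants: 7 (2R,3S)-3-ethynyl-3,7-dimethyloct-6-ene-1,2-diol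
Product: 8 primary TBS ether, (2R,3S)-1-(TBS-oxy)-3-ethynyl-3,7-dimethyloct-6-en-2-ol
Conditions: TBSCl (1.05 equiv), imidazole, CH2Cl2, 0 °C
Reagents that add atoms: tert-butyldimethylsilyl chloride CC(C)(C)[Si](C)(C)Cl
Why: Chemoselective silyl ether formation at the primary hydroxyl, the secondary one being neopentylic and much slower, leaves only one oxygen free for the later ring closure.

Step 4
Reactants: 8 primary TBS ether
Product: 9 (S)-epoxide, (2R,3S)-1-(TBS-oxy)-5-[(2S)-3,3-dimethyloxiran-2-yl]-3-ethynyl-3-methylpentan-2-ol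
Conditions: L-fructose-derived Shi ketone (1,2:4,5-di-O-isopropylidene-β-L-erythro-2,3-hexodiulo-2,6-pyranose, 30 mol %), KHSO5 (as the triple salt 2KHSO5·KHSO4·K2SO4), K2CO3, Bu4NHSO4, MeCN/CH2(OMe)2/aq. Na2B4O7 buffer (pH 10.5), 0 °C
Reagents that add atoms: potassium peroxymonosulfate [K+].[O-]S(=O)(=O)OO
Why: Shi asymmetric epoxidation, whose chiral dioxirane attacks the trisubstituted alkene through a spiro transition state, gives the (S)-epoxide under reagent control with this enantiomer of the ketone, the alkyne and the hindered free alcohol being inert.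

Step 5
Reactants: 9 (S)-epoxide
Product: 10 oxepanol, (3S,6S,7R)-7-[(TBS-oxy)methyl]-6-ethynyl-2,2,6-trimethyloxepan-3-ol
Conditions: (+)-camphor-10-sulfonic acid (10 mol %), CH2Cl2, 0 °C
Reagents that add atoms: none
Why: Acid-catalysed intramolecular epoxide opening (7-endo-tet etherification), in which the protonated epoxide is attacked at its dimethyl-substituted carbon where positive charge is best stabilised, forms ring B and leaves the secondary carbinol carbon in its (S) configuration because that carbon is not touched.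

Step 6
Reactants: 10 oxepanol
Product: 11 bis-TBS ether, (3S,6S,7R)-3-(TBS-oxy)-7-[(TBS-oxy)methyl]-6-ethynyl-2,2,6-trimethyloxepane
Conditions: TBSOTf, 2,6-lutidine, CH2Cl2, −78 → 0 °C
Reagents that add atoms: tert-butyldimethylsilyl trifluoromethanesulfonate CC(C)(C)[Si](C)(C)OS(=O)(=O)C(F)(F)F
Why: Silyl ether formation with the silyl triflate, which is reactive enough for a secondary alcohol flanked by a fully substituted carbon.

Step 7
Reactants: 11 bis-TBS ether
Product: 12 methyl ketone, 1-[(2R,3R,6S)-6-(TBS-oxy)-2-[(TBS-oxy)methyl]-3,7,7-trimethyloxepan-3-yl]ethan-1-one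
Conditions: Ph3PAuNTf2 (3 mol %), 1,4-dioxane/H2O (8:1), 60 °C
Reagents that add atoms: water O
Why: Gold-catalysed Markovnikov hydration of the terminal alkyne places oxygen on the internal carbon and gives the methyl ketone without touching a stereocentre.

Step 8
Reactants: 12 methyl ketone
Product: 14 enol triflate of 12, via potassium enolate 13 (not isolated)
Conditions: KN(SiMe3)2, THF, −78 °C; PhNTf2, −78 → 0 °C
Reagents that add atoms: N-phenylbis(trifluoromethanesulfonimide) FC(F)(F)S(=O)(=O)N(c1ccccc1)S(=O)(=O)C(F)(F)F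
Why: Enol triflate formation is regiochemically unambiguous because the only enolisable position of the ketone is its methyl group, the other α-carbon being quaternary.

Step 9
Reactants: 14 enol triflate
Product: 15 primary alcohol, 1-[(2R,3R,6S)-6-(TBS-oxy)-2-(hydroxymethyl)-3,7,7-trimethyloxepan-3-yl]ethenyl triflate
Conditions: HF·pyridine, pyridine, THF, 0 °C
Reagents that add atoms: none
Why: Selective desilylation with buffered HF·pyridine removes the primary silyl ether much faster than the secondary one shielded by the gem-dimethyl carbon and leaves the enol triflate intact.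

Step 10
Reactants: 15 primary alcohol
Product: 17 oxepane-2-carboxylic acid, via aldehyde 16 (not isolated)
Conditions: TEMPO (20 mol %), PhI(OAc)2 (2.2 equiv), MeCN/H2O (1:1), rt
Reagents that add atoms: water O
Why: Oxoammonium (TEMPO) oxidation takes the primary alcohol through the aldehyde hydrate to the acid under near-neutral conditions that the enol triflate and the silyl ether tolerate.

Step 11
Reactants: 17 oxepane-2-carboxylic acid; 18 N-hydroxyphthalimide
Product: 19 N-acyloxyphthalimide (redox-active ester) of 17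
Conditions: N,N'-diisopropylcarbodiimide, DMAP (5 mol %), CH2Cl2, 0 °C → rt
Reagents that add atoms: none
Why: Carbodiimide-mediated (Steglich-type) esterification installs the redox-active ester before the electrophilic dienone exists, so that no free carboxyl ever faces a Michael acceptor.

Step 12
Reactants: 19 N-acyloxyphthalimide enol triflate; 20 tributyl(vinyl)stannane
Product: 21 dienone redox-active ester, 1,3-dioxoisoindolin-2-yl (2R,3S,6S)-6-(TBS-oxy)-3,7,7-trimethyl-3-(3-oxopenta-1,4-dien-2-yl)oxepane-2-carboxylate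
Conditions: Pd(PPh3)4 (5 mol %), LiCl (3 equiv), CO (3 atm), THF, 55 °C, dark
Reagents that add atoms: carbon monoxide [C-]#[O+]
Why: Carbonylative Stille coupling, in which zerovalent palladium inserts into the C–OTf bond, CO insertion at the hindered alkenylpalladium outruns direct transmetalation, and vinyl transfer from tin followed by reductive elimination gives the cross-conjugated dienone under neutral conditions that the N-acyloxyphthalimide should survive.

Step 13
Reactants: 21 dienone redox-active ester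
Product: 22 trans-fused enone, (3S,5aS,9aS)-3-(TBS-oxy)-2,2,5a-trimethyl-6-methylideneoctahydro-1-benzoxepin-7(2H)-one
Conditions: undivided cell, graphite-felt cathode, Zn anode, n-Bu4NBF4 (0.1 M), N,N-dimethylacetamide, CF3CH2OH (5 equiv), constant current (about 2.2 F/mol), 5 mM, rt, Ar
Reagents that add atoms: none
Why: Cathodic one-electron reduction of the N-acyloxyphthalimide gives a radical anion that fragments to phthalimide anion, CO2 and the α-alkoxy radical at the oxepane carbon next to oxygen; this nucleophilic radical adds to the terminal carbon of the vinyl ketone, and the resulting α-keto radical is reduced and protonated by trifluoroethanol, the exocyclic methylene of the cross-conjugated system staying in place. The closest known reaction type is the electroreductive decarboxylative Giese addition of redox-active esters to enones (graphite cathode, sacrificial zinc anode), run here intramolecularly and dilute. Ring A closes in the 6-endo-trig mode, favoured over 5-exo because the carbonyl lies inside the forming ring and only the unsubstituted β-carbon is polarity-matched and sterically open. The single new stereocentre, the ring-fusion CH–O carbon (9aS), is controlled by the adjacent quaternary carbon through a chair-like transition state in which the C–O and C–CH2 bonds of ring B are both equatorial on the forming ring and the angular methyl is axial. The selectivity the step needs is trans ring fusion, and what should secure it is that this arrangement puts the bulky dienone arm anti to the ring C–O bond and leaves only the small methyl gauche to the ring oxygen and its gem-dimethyl carbon, while the flexible seven-membered ring spans two equatorial sites without strain; the configuration of the carboxyl-bearing carbon of 21 is irrelevant because the radical is planarised. Chemoselectivity rests on the ester being reduced at a potential well short of that of the dienone and on limiting the charge passed.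

Step 14
Reactants: 22 trans-fused enone
Product: 23 keto sulfone, (3S,5aS,6S,9aS)-6-[(benzenesulfonyl)methyl]-3-(TBS-oxy)-2,2,5a-trimethyloctahydro-1-benzoxepin-7(2H)-one
Conditions: PhSO2Na (2 equiv), AcOH (3 equiv), THF/H2O, rt
Reagents that add atoms: sodium benzenesulfinate [Na+].[O-]S(=O)c1ccccc1
Why: Conjugate (sulfa-Michael) addition of benzenesulfinate to the exocyclic enone, with the new α-stereocentre settling through enolisation and reversible addition in the equatorial arrangement that keeps the side chain cis to the angular methyl (6S).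

Step 15
Reactants: 23 keto sulfone
Product: 24 tertiary alcohol, (3S,5aS,6S,7R,9aS)-6-[(benzenesulfonyl)methyl]-3-(TBS-oxy)-2,2,5a,7-tetramethyldecahydro-1-benzoxepin-7-ol
Conditions: CeCl3 (anhydrous), MeLi, THF, −78 °C
Reagents that add atoms: methyllithium [Li]C
Why: Organocerium 1,2-addition, non-basic enough to spare the β-sulfonyl ketone from elimination, brings the methyl group in equatorially because the axial path is blocked by the 1,3-diaxial angular methyl, so the hydroxyl ends up axial (7R).

Step 16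
Reactants: 24 tertiary alcohol
Product: 25 diol sulfone, (3S,5aS,6S,7R,9aS)-6-[(benzenesulfonyl)methyl]-2,2,5a,7-tetramethyldecahydro-1-benzoxepine-3,7-diol
Conditions: Bu4NF, THF, 45 °C
Reagents that add atoms: none
Why: Fluoride-mediated desilylation frees the secondary hydroxyl of this half so that it can later be told apart from the still silylated hydroxyl of the other half.

Step 17
Reactants: 25 diol sulfone
Product: 26 bis-TMS ether of 25
Conditions: TMSOTf (2.5 equiv), 2,6-lutidine, CH2Cl2, −78 → 0 °C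
Reagents that add atoms: trimethylsilyl trifluoromethanesulfonate C[Si](C)(C)OS(=O)(=O)C(F)(F)F
Why: Silylation with trimethylsilyl triflate masks both hydroxyls, including the hindered tertiary one, as ethers that tolerate butyllithium at low temperature yet fall off in dilute acid.

Step 18
Reactants: 26 bis-TMS sulfone; 22 trans-fused enone
Product: 29 keto diol sulfone (left ketone unit joined through CH2–CH(SO2Ph) to the right diol unit), via lithiated sulfone 27 (not isolated), via bis(trimethylsilyl) ether adduct 28 (not isolated)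
Conditions: 26, n-BuLi (1.05 equiv), THF, −78 °C; HMPA (3 equiv); 22, −78 → −40 °C; AcOH, −78 °C; then 1 M HCl, THF/MeOH, 0 °C
Reagents that add atoms: none
Why: Michael addition of an α-sulfonyl carbanion, steered to the 1,4-mode by HMPA and by the unhindered terminal CH2 of the enone, forms the central C–C bond, protonation of the enolate from the axial direction opposite the angular methyl places the new chain equatorial (also the thermodynamic arrangement, 6S in the ketone), and dilute acid then removes the two trimethylsilyl groups.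

Step 19
Reactants: 29 keto diol sulfone
Product: 30 methylidene diol sulfone
Conditions: Ph3PCH3Br (8 equiv), KOt-Bu (7.5 equiv), toluene/THF, rt → 60 °C
Reagents that add atoms: methyltriphenylphosphonium bromide C[P+](c1ccccc1)(c1ccccc1)c1ccccc1.[Br-]
Why: Wittig methylenation of the ring ketone with excess non-stabilised ylide (the free hydroxyls hold part of the base as alkoxides), the adjacent stereocentre being already in its preferred equatorial arrangement and therefore safe in the basic medium.

Step 20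
Reactants: 30 methylidene diol sulfone
Product: 31 methylidene diol
Conditions: Na/Hg (6% Na), Na2HPO4, MeOH/THF, −20 → 0 °C
Reagents that add atoms: none
Why: Reductive desulfonylation by electron transfer from sodium amalgam replaces the C–S bond by C–H (no β-leaving group is present for elimination) and removes the only undefined stereocentre without touching the 1,1-disubstituted alkene.

Step 21
Reactants: 31 methylidene diol
Product: 32 diacetate TBS ether
Conditions: Ac2O, Et3N, DMAP (1 equiv), CH2Cl2, 40 °C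
Reagents that add atoms: acetic anhydride CC(=O)OC(C)=O
Why: DMAP-catalysed acylation (Steglich-type acetylation) esterifies the secondary and, more slowly, the hindered axial tertiary hydroxyl, while the silyl ether keeps the third oxygen out of play.

Step 22
Reactants: 32 diacetate TBS ether
Product: 33 CNP0412606.1
Conditions: HF·pyridine, THF, 0 °C → rt
Reagents that add atoms: none
Why: Fluoride-mediated desilylation with HF·pyridine, mild enough for the two acetates and the exocyclic alkene, releases the last hydroxyl and gives the target.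

**Compound list**

1 | geraniol, (2E)-3,7-dimethylocta-2,6-dien-1-ol | CC(C)=CCC/C(C)=C/CO | starting material
2 | (2S,3S)-2,3-epoxygeraniol, [(2S,3S)-3-methyl-3-(4-methylpent-3-en-1-yl)oxiran-2-yl]methanol | OC[C@@H]1O[C@@]1(C)CCC=C(C)C | intermediate
3 | (trimethylsilyl)acetylene | C#C[Si](C)(C)C | starting material
4 | lithium (trimethylsilyl)acetylide | [Li]C#C[Si](C)(C)C | intermediate
5 | diethyl[(trimethylsilyl)ethynyl]alane | CC[Al](CC)C#C[Si](C)(C)C | intermediate
6 | (2R,3S)-3,7-dimethyl-3-[(trimethylsilyl)ethynyl]oct-6-ene-1,2-diol | OC[C@H](O)[C@](C)(C#C[Si](C)(C)C)CCC=C(C)C | intermediate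
7 | (2R,3S)-3-ethynyl-3,7-dimethyloct-6-ene-1,2-diol | OC[C@H](O)[C@](C)(C#C)CCC=C(C)C | intermediate
8 | (2R,3S)-1-[(tert-butyldimethylsilyl)oxy]-3-ethynyl-3,7-dimethyloct-6-en-2-ol | CC(C)(C)[Si](C)(C)OC[C@H](O)[C@](C)(C#C)CCC=C(C)C | intermediate
9 | (2R,3S)-1-[(tert-butyldimethylsilyl)oxy]-5-[(2S)-3,3-dimethyloxiran-2-yl]-3-ethynyl-3-methylpentan-2-ol | CC(C)(C)[Si](C)(C)OC[C@H](O)[C@](C)(C#C)CC[C@@H]1OC1(C)C | intermediate
10 | (3S,6S,7R)-7-{[(tert-butyldimethylsilyl)oxy]methyl}-6-ethynyl-2,2,6-trimethyloxepan-3-ol | CC(C)(C)[Si](C)(C)OC[C@@H]1OC(C)(C)[C@@H](O)CC[C@@]1(C)C#C | intermediate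
11 | (3S,6S,7R)-3-[(tert-butyldimethylsilyl)oxy]-7-{[(tert-butyldimethylsilyl)oxy]methyl}-6-ethynyl-2,2,6-trimethyloxepane | CC(C)(C)[Si](C)(C)OC[C@@H]1OC(C)(C)[C@@H](O[Si](C)(C)C(C)(C)C)CC[C@@]1(C)C#C | intermediate
12 | 1-[(2R,3R,6S)-6-[(tert-butyldimethylsilyl)oxy]-2-{[(tert-butyldimethylsilyl)oxy]methyl}-3,7,7-trimethyloxepan-3-yl]ethan-1-one | CC(C)(C)[Si](C)(C)OC[C@@H]1OC(C)(C)[C@@H](O[Si](C)(C)C(C)(C)C)CC[C@@]1(C)C(C)=O | intermediate
13 | potassium 1-[(2R,3R,6S)-6-[(tert-butyldimethylsilyl)oxy]-2-{[(tert-butyldimethylsilyl)oxy]methyl}-3,7,7-trimethyloxepan-3-yl]ethen-1-olate | CC(C)(C)[Si](C)(C)OC[C@@H]1OC(C)(C)[C@@H](O[Si](C)(C)C(C)(C)C)CC[C@@]1(C)C(=C)[O-].[K+] | intermediate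
14 | 1-[(2R,3R,6S)-6-[(tert-butyldimethylsilyl)oxy]-2-{[(tert-butyldimethylsilyl)oxy]methyl}-3,7,7-trimethyloxepan-3-yl]ethenyl trifluoromethanesulfonate | CC(C)(C)[Si](C)(C)OC[C@@H]1OC(C)(C)[C@@H](O[Si](C)(C)C(C)(C)C)CC[C@@]1(C)C(=C)OS(=O)(=O)C(F)(F)F | intermediate
15 | 1-[(2R,3R,6S)-6-[(tert-butyldimethylsilyl)oxy]-2-(hydroxymethyl)-3,7,7-trimethyloxepan-3-yl]ethenyl trifluoromethanesulfonate | OC[C@@H]1OC(C)(C)[C@@H](O[Si](C)(C)C(C)(C)C)CC[C@@]1(C)C(=C)OS(=O)(=O)C(F)(F)F | intermediate
16 | 1-[(2R,3R,6S)-6-[(tert-butyldimethylsilyl)oxy]-2-formyl-3,7,7-trimethyloxepan-3-yl]ethenyl trifluoromethanesulfonate | O=C[C@@H]1OC(C)(C)[C@@H](O[Si](C)(C)C(C)(C)C)CC[C@@]1(C)C(=C)OS(=O)(=O)C(F)(F)F | intermediate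
17 | (2R,3R,6S)-6-[(tert-butyldimethylsilyl)oxy]-3,7,7-trimethyl-3-{1-[(trifluoromethanesulfonyl)oxy]ethenyl}oxepane-2-carboxylic acid | OC(=O)[C@@H]1OC(C)(C)[C@@H](O[Si](C)(C)C(C)(C)C)CC[C@@]1(C)C(=C)OS(=O)(=O)C(F)(F)F | intermediate
18 | N-hydroxyphthalimide | ON1C(=O)c2ccccc2C1=O | starting material
19 | 1,3-dioxoisoindolin-2-yl (2R,3R,6S)-6-[(tert-butyldimethylsilyl)oxy]-3,7,7-trimethyl-3-{1-[(trifluoromethanesulfonyl)oxy]ethenyl}oxepane-2-carboxylate | O=C(ON1C(=O)c2ccccc2C1=O)[C@@H]3OC(C)(C)[C@@H](O[Si](C)(C)C(C)(C)C)CC[C@@]3(C)C(=C)OS(=O)(=O)C(F)(F)F | intermediate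
20 | tributyl(vinyl)stannane | C=C[Sn](CCCC)(CCCC)CCCC | starting material
21 | 1,3-dioxoisoindolin-2-yl (2R,3S,6S)-6-[(tert-butyldimethylsilyl)oxy]-3,7,7-trimethyl-3-(3-oxopenta-1,4-dien-2-yl)oxepane-2-carboxylate | O=C(ON1C(=O)c2ccccc2C1=O)[C@@H]3OC(C)(C)[C@@H](O[Si](C)(C)C(C)(C)C)CC[C@@]3(C)C(=C)C(=O)C=C | intermediate
22 | (3S,5aS,9aS)-3-[(tert-butyldimethylsilyl)oxy]-2,2,5a-trimethyl-6-methylideneoctahydro-1-benzoxepin-7(2H)-one (trans-fused) | O=C1CC[C@@H]2OC(C)(C)[C@@H](O[Si](C)(C)C(C)(C)C)CC[C@@]2(C)C1=C | intermediate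
23 | (3S,5aS,6S,9aS)-6-[(benzenesulfonyl)methyl]-3-[(tert-butyldimethylsilyl)oxy]-2,2,5a-trimethyloctahydro-1-benzoxepin-7(2H)-one | O=C1CC[C@@H]2OC(C)(C)[C@@H](O[Si](C)(C)C(C)(C)C)CC[C@@]2(C)[C@@H]1CS(=O)(=O)c3ccccc3 | intermediate
24 | (3S,5aS,6S,7R,9aS)-6-[(benzenesulfonyl)methyl]-3-[(tert-butyldimethylsilyl)oxy]-2,2,5a,7-tetramethyldecahydro-1-benzoxepin-7-ol | C[C@@]1(O)CC[C@@H]2OC(C)(C)[C@@H](O[Si](C)(C)C(C)(C)C)CC[C@@]2(C)[C@@H]1CS(=O)(=O)c3ccccc3 | intermediate
25 | (3S,5aS,6S,7R,9aS)-6-[(benzenesulfonyl)methyl]-2,2,5a,7-tetramethyldecahydro-1-benzoxepine-3,7-diol | C[C@@]1(O)CC[C@@H]2OC(C)(C)[C@@H](O)CC[C@@]2(C)[C@@H]1CS(=O)(=O)c3ccccc3 | intermediate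
26 | (3S,5aS,6S,7R,9aS)-6-[(benzenesulfonyl)methyl]-2,2,5a,7-tetramethyl-3,7-bis[(trimethylsilyl)oxy]decahydro-1-benzoxepine | C[C@@]1(O[Si](C)(C)C)CC[C@@H]2OC(C)(C)[C@@H](O[Si](C)(C)C)CC[C@@]2(C)[C@@H]1CS(=O)(=O)c3ccccc3 | intermediate
27 | lithium salt of the α-sulfonyl carbanion of 26 | C[C@@]1(O[Si](C)(C)C)CC[C@@H]2OC(C)(C)[C@@H](O[Si](C)(C)C)CC[C@@]2(C)[C@@H]1[CH-]S(=O)(=O)c3ccccc3.[Li+] | intermediate
28 | (3S,5aS,6S,9aS)-6-{2-(benzenesulfonyl)-2-[(3S,5aS,6S,7R,9aS)-2,2,5a,7-tetramethyl-3,7-bis[(trimethylsilyl)oxy]decahydro-1-benzoxepin-6-yl]ethyl}-3-[(tert-butyldimethylsilyl)oxy]-2,2,5a-trimethyloctahydro-1-benzoxepin-7(2H)-one | O=C1CC[C@@H]2OC(C)(C)[C@@H](O[Si](C)(C)C(C)(C)C)CC[C@@]2(C)[C@@H]1CC(S(=O)(=O)c3ccccc3)[C@H]4[C@]5(C)CC[C@H](O[Si](C)(C)C)C(C)(C)O[C@H]5CC[C@@]4(C)O[Si](C)(C)C | intermediate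
29 | (3S,5aS,6S,9aS)-6-{2-(benzenesulfonyl)-2-[(3S,5aS,6S,7R,9aS)-3,7-dihydroxy-2,2,5a,7-tetramethyldecahydro-1-benzoxepin-6-yl]ethyl}-3-[(tert-butyldimethylsilyl)oxy]-2,2,5a-trimethyloctahydro-1-benzoxepin-7(2H)-one | O=C1CC[C@@H]2OC(C)(C)[C@@H](O[Si](C)(C)C(C)(C)C)CC[C@@]2(C)[C@@H]1CC(S(=O)(=O)c3ccccc3)[C@H]4[C@]5(C)CC[C@H](O)C(C)(C)O[C@H]5CC[C@@]4(C)O | intermediate
30 | (3S,5aS,6S,7R,9aS)-6-{1-(benzenesulfonyl)-2-[(3S,5aS,6R,9aS)-3-[(tert-butyldimethylsilyl)oxy]-2,2,5a-trimethyl-7-methylidenedecahydro-1-benzoxepin-6-yl]ethyl}-2,2,5a,7-tetramethyldecahydro-1-benzoxepine-3,7-diol | C=C1CC[C@@H]2OC(C)(C)[C@@H](O[Si](C)(C)C(C)(C)C)CC[C@@]2(C)[C@@H]1CC(S(=O)(=O)c3ccccc3)[C@H]4[C@]5(C)CC[C@H](O)C(C)(C)O[C@H]5CC[C@@]4(C)O | intermediate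
31 | (3S,5aS,6S,7R,9aS)-6-{2-[(3S,5aS,6R,9aS)-3-[(tert-butyldimethylsilyl)oxy]-2,2,5a-trimethyl-7-methylidenedecahydro-1-benzoxepin-6-yl]ethyl}-2,2,5a,7-tetramethyldecahydro-1-benzoxepine-3,7-diol | C=C1CC[C@@H]2OC(C)(C)[C@@H](O[Si](C)(C)C(C)(C)C)CC[C@@]2(C)[C@@H]1CC[C@H]3[C@]4(C)CC[C@H](O)C(C)(C)O[C@H]4CC[C@@]3(C)O | intermediate
32 | (3S,5aS,6S,7R,9aS)-6-{2-[(3S,5aS,6R,9aS)-3-[(tert-butyldimethylsilyl)oxy]-2,2,5a-trimethyl-7-methylidenedecahydro-1-benzoxepin-6-yl]ethyl}-2,2,5a,7-tetramethyldecahydro-1-benzoxepine-3,7-diyl diacetate | C=C1CC[C@@H]2OC(C)(C)[C@@H](O[Si](C)(C)C(C)(C)C)CC[C@@]2(C)[C@@H]1CC[C@H]3[C@]4(C)CC[C@H](OC(C)=O)C(C)(C)O[C@H]4CC[C@@]3(C)OC(C)=O | intermediate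
33 | CNP0412606.1, (3S,5aS,6S,7R,9aS)-6-{2-[(3S,5aS,6R,9aS)-3-hydroxy-2,2,5a-trimethyl-7-methylidenedecahydro-1-benzoxepin-6-yl]ethyl}-2,2,5a,7-tetramethyldecahydro-1-benzoxepine-3,7-diyl diacetate | C=C1CC[C@@H]2OC(C)(C)[C@@H](O)CC[C@@]2(C)[C@@H]1CC[C@H]1[C@]2(C)CC[C@H](OC(C)=O)C(C)(C)O[C@H]2CC[C@@]1(C)OC(C)=O | target

**Step count**

Total step count: 22. Longest linear sequence: 22 steps (geraniol to the target through the right half; enone 22 enters a second time, unchanged, in step 18).

**Steps most likely to fail**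

Step 13. The closure may suffer from poor facial selectivity at the planarised radical carbon, giving a cis ring fusion that cannot be repaired because that carbon is not epimerisable, or from reduction of the radical before it cyclises. The fallback keeps the configuration of the oxepane CH–O carbon, which already matches the target once its carbon substituent becomes the ring CH2, and closes ring A at another bond. It sets out from alcohol 15. Dess–Martin oxidation is stopped at aldehyde 16 (here isolated), and Wittig methylenation gives the 2-vinyl oxepane enol triflate F1. Carbonylative Stille coupling with 20, as in step 12, gives the trienone F2. Ring-closing metathesis of the two monosubstituted vinyl groups with the second-generation Grubbs catalyst gives the trans-fused methylidene cyclohexenone F3. PhSO2Na/AcOH adds to the exocyclic methylene to give the sulfonyl enone F4, and hydrogenation of the ring alkene (H2, Pd/C) comes back to the route at keto sulfone 23. The portion of enone 22 needed in step 18 would then be made from 23 by DBU-induced loss of benzenesulfinate.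

Step 5. The hindered hydroxyl may attack the secondary epoxide carbon instead (6-exo closure to a tetrahydropyran), or the activated epoxide may rearrange by hydride shift. The fallback gives up the epoxide as electrophile and sets out from alkene 8, skipping step 4. Phenylselenoetherification with N-(phenylseleno)phthalimide and catalytic acid closes the ring at the more substituted alkene carbon and gives the selenide F5. Oxidation with H2O2 and selenoxide elimination give the ring alkene F6. mCPBA gives the epoxide F7, which LiAlH4 opens at the carbon remote from the gem-dimethyl group to the oxepan-3-ol epimer mixture F8. Dess–Martin oxidation gives the oxepan-3-one F9. Corey–Bakshi–Shibata reduction ((R)-2-methyl-CBS-oxazaborolidine, catecholborane, the O–CMe2 carbon acting as the large group) should set the (3S) carbinol and comes back to the route at oxepanol 10.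

Step 18. The carbanion may add to the carbonyl group or merely deprotonate the enone at its α′-CH2 instead of adding in the conjugate sense. The fallback forms the same bond by a radical conjugate addition, which needs no base. It sets out from enone 22. Conjugate addition of PhSeNa (from PhSeSePh and NaBH4) gives the β-seleno ketone F10. MeLi/CeCl3, as in step 15, gives the tertiary alcohol F11, and Bu4NF gives the seleno diol F12. Its primary alkyl radical, generated with (Me3Si)3SiH and AIBN, adds to a second portion of 22 to give the keto diol F13. The ring CH next to the ketone takes up hydrogen there and can be equilibrated to the equatorial arrangement if needed. Wittig methylenation, as in step 19, comes back to the route at diol 31, so steps 16, 17 and 20 fall away.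

**Further compounds**

F1 | step 13 | 1-[(2S,3R,6S)-6-[(tert-butyldimethylsilyl)oxy]-2-ethenyl-3,7,7-trimethyloxepan-3-yl]ethenyl trifluoromethanesulfonate | C=C[C@@H]1OC(C)(C)[C@@H](O[Si](C)(C)C(C)(C)C)CC[C@@]1(C)C(=C)OS(=O)(=O)C(F)(F)F
F2 | step 13 | 2-[(2S,3S,6S)-6-[(tert-butyldimethylsilyl)oxy]-2-ethenyl-3,7,7-trimethyloxepan-3-yl]penta-1,4-dien-3-one | C=C[C@@H]1OC(C)(C)[C@@H](O[Si](C)(C)C(C)(C)C)CC[C@@]1(C)C(=C)C(=O)C=C
F3 | step 13 | (3S,5aS,9aS)-3-[(tert-butyldimethylsilyl)oxy]-2,2,5a-trimethyl-6-methylidene-3,4,5,5a,6,9a-hexahydro-1-benzoxepin-7(2H)-one | O=C1C=C[C@@H]2OC(C)(C)[C@@H](O[Si](C)(C)C(C)(C)C)CC[C@@]2(C)C1=C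
F4 | step 13 | (3S,5aS,6S,9aS)-6-[(benzenesulfonyl)methyl]-3-[(tert-butyldimethylsilyl)oxy]-2,2,5a-trimethyl-3,4,5,5a,6,9a-hexahydro-1-benzoxepin-7(2H)-one | O=C1C=C[C@@H]2OC(C)(C)[C@@H](O[Si](C)(C)C(C)(C)C)CC[C@@]2(C)[C@@H]1CS(=O)(=O)c3ccccc3
F5 | step 5 | tert-butyl{[(2R,3S)-3-ethynyl-3,7,7-trimethyl-6-(phenylselanyl)oxepan-2-yl]methoxy}dimethylsilane (both C6 epimers) | CC(C)(C)[Si](C)(C)OC[C@@H]1OC(C)(C)C([Se]c2ccccc2)CC[C@@]1(C)C#C
F6 | step 5 | tert-butyl{[(2R,3S)-3-ethynyl-3,7,7-trimethyl-2,3,4,7-tetrahydrooxepin-2-yl]methoxy}dimethylsilane | CC(C)(C)[Si](C)(C)OC[C@@H]1OC(C)(C)C=CC[C@@]1(C)C#C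
F7 | step 5 | tert-butyl{[(2R,3S)-5,6-epoxy-3-ethynyl-3,7,7-trimethyloxepan-2-yl]methoxy}dimethylsilane (either epoxide face) | CC(C)(C)[Si](C)(C)OC[C@@H]1OC(C)(C)C2OC2C[C@@]1(C)C#C
F8 | step 5 | (6S,7R)-7-{[(tert-butyldimethylsilyl)oxy]methyl}-6-ethynyl-2,2,6-trimethyloxepan-3-ol (both C3 epimers) | CC(C)(C)[Si](C)(C)OC[C@@H]1OC(C)(C)C(O)CC[C@@]1(C)C#C
F9 | step 5 | (6S,7R)-7-{[(tert-butyldimethylsilyl)oxy]methyl}-6-ethynyl-2,2,6-trimethyloxepan-3-one | CC(C)(C)[Si](C)(C)OC[C@@H]1OC(C)(C)C(=O)CC[C@@]1(C)C#C
F10 | step 18 | (3S,5aS,6S,9aS)-3-[(tert-butyldimethylsilyl)oxy]-2,2,5a-trimethyl-6-[(phenylselanyl)methyl]octahydro-1-benzoxepin-7(2H)-one | O=C1CC[C@@H]2OC(C)(C)[C@@H](O[Si](C)(C)C(C)(C)C)CC[C@@]2(C)[C@@H]1C[Se]c3ccccc3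
F11 | step 18 | (3S,5aS,6S,7R,9aS)-3-[(tert-butyldimethylsilyl)oxy]-2,2,5a,7-tetramethyl-6-[(phenylselanyl)methyl]decahydro-1-benzoxepin-7-ol | C[C@@]1(O)CC[C@@H]2OC(C)(C)[C@@H](O[Si](C)(C)C(C)(C)C)CC[C@@]2(C)[C@@H]1C[Se]c3ccccc3
F12 | step 18 | (3S,5aS,6S,7R,9aS)-2,2,5a,7-tetramethyl-6-[(phenylselanyl)methyl]decahydro-1-benzoxepine-3,7-diol | C[C@@]1(O)CC[C@@H]2OC(C)(C)[C@@H](O)CC[C@@]2(C)[C@@H]1C[Se]c3ccccc3
F13 | step 18 | (3S,5aS,6S,9aS)-3-[(tert-butyldimethylsilyl)oxy]-6-{2-[(3S,5aS,6S,7R,9aS)-3,7-dihydroxy-2,2,5a,7-tetramethyldecahydro-1-benzoxepin-6-yl]ethyl}-2,2,5a-trimethyloctahydro-1-benzoxepin-7(2H)-one | O=C1CC[C@@H]2OC(C)(C)[C@@H](O[Si](C)(C)C(C)(C)C)CC[C@@]2(C)[C@@H]1CC[C@H]3[C@]4(C)CC[C@H](O)C(C)(C)O[C@H]4CC[C@@]3(C)O
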